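The earlier runs differ in free base by 0.0310 M, more than the 0.0280 M between north-east and west, yet their electrophile readings at 25.0 h differ by 0.3 percentage points, less than the 5 points that counts as a change, with a scatter of 0.3 points. For any answer but no change, free base would have to begin to matter after 25.0 h. The plain way is for the 0.0400 M of free base in north-east, the flask with the smallest charge of it, to run out before 50 h.

in all of them: electrophile 0.050 M; nucleophile 0.125 M
- Friday's: free base 0.043 M; run made earlier
- Saturday's: free base 0.054 M; run made earlier
- Thursday's: free base 0.074 M; run made earlier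
- north-east: free base 0.0400 M; time 50 h
- west: free base 0.0680 M; time 50 h
- south-east: free base 0.0520 M; time 50 h

| run | time / h | electrophile / % | product / % |
|---|---|---|---|
| Friday's | 2.00 | 93.8 | 6.4 |
| Friday's | 6.00 | 83.7 | 16.5 |
| Friday's | 12.0 | 73.0 | 27.2 |
| Friday's | 20.0 | 61.7 | 37.7 |
| Friday's | 25.0 | 56.4 | 43.6 |
| Saturday's | 2.00 | 93.4 | 6.2 |
| Saturday's | 6.00 | 84.1 | 16.0 |
| Saturday's | 12.0 | 72.9 | 27.3 |
| Saturday's | 20.0 | 61.8 | 38.3 |
| Saturday's | 25.0 | 56.7 | 43.7 |
| Thursday's | 2.00 | 94.1 | 6.9 |
| Thursday's | 6.00 | 83.6 | 16.1 |
| Thursday's | 12.0 | 72.3 | 26.6 |
| Thursday's | 20.0 | 61.9 | 38.3 |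
| Thursday's | 25.0 | 56.7 | 43.6 |

(standard deviation of a reading: 0.3 percentage points)

- a reading or a percentage of product counts all its forms, free or not

* part of the electrophile that has reacted at the end, north-east
* part of the electrophile that has reacted at the end, west
* part of the electrophile that has reacted at the end, south-east
* what raising the concentration of free base from its lowest to its highest value here does to the part of the electrophile that has reacted (changes below 5 percentage points count as none) (it falls / no change / it rises)

So the amount of product at 50 h is wanted. Electrophile is the limiting reagent of the charge. If the rate is k[electrophile][nucleophile] and one nucleophile goes with each electrophile, the logarithm of [nucleophile]/[electrophile] climbs in a straight line. The mean electrophile reading at 25.0 h, 56.6 %, gives the read constant, k taken over the whole stretch from the start, 0.202 M⁻¹ h⁻¹, and so a time constant of 66.1 h for that logarithm. The mean reading at 2.00 h gives 0.261 M⁻¹ h⁻¹, which is more, so the k read off the runs is falling and this reckoning is likely to run high. Carried to 50 h, the ratio reaches 5.33, which means 65.4 % of the electrophile reacted. That is 0.0327 M of product, less than the 0.0400 M of free base in north-east, so even one free base taken per product leaves some, and no change is expected.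

The forecast gives 62 %, 62 % and 62 %, lower than this reckoning, and no change, on the ground that “the rate is effectively zero order in base while base remains”.

The flasks give 61.3 % in north-east, 61.4 % in west and 61.3 % in south-east, below the reckoned figure, and the trend is no change, a change of 0.039 points.

    nucleophile + acid set free ⇌ idle adduct A, settled at all times (K = 2.70 M⁻¹)
    nucleophile ⇌ dormant form (K = 0.220, k = 0.0660 h⁻¹)
    nucleophile + product ⇌ idle adduct B, settled at all times (K = 8.00 M⁻¹)
    acid set free + free base ⇌ salt of the base (K = 6500 M⁻¹, k = 1.60 M⁻¹ h⁻¹)
    nucleophile + acid set free ⇌ protonated nucleophile, settled at all times (K = 2500 M⁻¹)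
    electrophile + nucleophile → acid set free + product (k = 0.290 M⁻¹ h⁻¹)

At the end of north-east, protonated nucleophile stands at 0.0299 M and salt of the base at 4.38 × 10⁻⁴ M, with 99 % of the free base still free. Put to a neighbour of west with nucleophile cut to 0.075 M, the read constant gives a ratio of 1.93 and 46.3 % reacted, and that flask stands at 42.5 %.

The numbers in the tables were computed for an exercise, noise included.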